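**Retrosynthetic overview**
1. Ring D is closed last by forming C13–C16 in a deoxygenative 5-exo-dig radical cyclization. The enabling feature: C13 of ring C and C16 of the C8 propargyl group sit 1,3 across C14 on the cyclohexane ring C (chain C13–C14–C8–C15–C16≡C17), so a C13 radical from a temporary C13 carbinol closes ring D (C8, C14, C13, C16, C15) and C17 becomes the exocyclic methylene.
2. Ring A (C1–C5, C10) comes from ring-closing metathesis (C2=C3), then OsO4 from the face opposite the lactone gives the 2β,3β-diol; C4 becomes quaternary by convex-face vinylation of the lactone enolate.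
3. The δ-lactone (C19–O–C20) and the C4–C5 bond come from an intramolecular Michael addition of a C20 propionate enolate to the C5=C6 enoate.
4. C10 is made quaternary by two γ-alkylations of a β-keto ester dianion, C8 by a Sakurai conjugate 2-bromoallylation.
5. Rings B and C are formed together by a Pauson–Khand reaction of a 1,7-enynoate from (R)-1,2-epoxy-5-hexene. Ring order: B and C, lactone, A, D.

Key step: step 21

Remark: gibberellane numbering (C1–C20) is used for all intermediates. C6 in 6–10, C10 in 7, the carbinol carbon C5 in 9 and 10, C4 in 14 and the side-chain carbinol in 15 are epimer mixtures that converge in later steps and are drawn without configuration.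

**Route**

Step 1
Reactants: 1 (R)-2-(but-3-en-1-yl)oxirane
Product: 2 (R)-oct-7-en-1-yn-4-ol
Conditions: lithium acetylide–ethylenediamine complex, DMSO, rt; water work-up
Reagents that add atoms: lithium acetylide–ethylenediamine complex [Li+].[C-]#C.NCCN
Why: SN2 opening of the terminal epoxide at its CH2 terminus by the acetylide (epoxide alkynylation); the stereocenter (future C13) is untouched.

Step 2
Reactants: 2 (R)-oct-7-en-1-yn-4-ol
Product: 3 TBDPS ether of 2
Conditions: TBDPSCl, imidazole, DMF, rt
Reagents that add atoms: tert-butyl(chloro)diphenylsilane CC(C)(C)[Si](Cl)(c1ccccc1)c1ccccc1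
Why: Standard silylation; the bulky silyl ether should survive the Lewis acids, strong bases and oxidants used before step 19.

Step 3
Reactants: 3 TBDPS ether of 2
Product: 4 methyl (R)-5-silyloxynon-8-en-2-ynoate
Conditions: n-BuLi (1.1 equiv), THF, −78 °C; ClCO2Me, −78 to 0 °C
Reagents that add atoms: methyl chloroformate COC(=O)Cl
Why: Deprotonation of the terminal alkyne and C-acylation of the lithium acetylide install C7.

Step 4
Reactants: 4 methyl (R)-5-silyloxynon-8-en-2-ynoate
Product: 5 bicyclic enone ester (C5 ketone, C6=C8, C9-H cis to C13-O)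
Conditions: [RhCl(CO)2]2 (5 mol %), CO (1 atm), dibutyl ether, 130 °C
Reagents that add atoms: carbon monoxide [C-]#[O+]
Why: Rhodium-catalyzed intramolecular Pauson–Khand cyclocarbonylation forms rings B and C and inserts CO as C5; C9 is set by a chair-like metallacycle with the C13 silyloxy group equatorial, and the minor C9 epimer would be removed by chromatography.

Step 5
Reactants: 5 bicyclic enone ester
Product: 6 cis-fused β-keto ester with the 2-bromoallyl group on C8
Conditions: (2-bromoallyl)trimethylsilane (1.5 equiv), TiCl4 (1.1 equiv), CH2Cl2, −78 °C; water work-up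
Reagents that add atoms: (2-bromoallyl)trimethylsilane C=C(Br)C[Si](C)(C)C
Why: Hosomi–Sakurai conjugate allylation of the chelated alkylidene β-keto ester; the allylsilane should add to C8 on the convex face, cis to C9-H, giving the cis-fused hydrindanone and the C8 quaternary center.

Step 6
Reactants: 6 cis-fused β-keto ester
Product: 7 C10-(benzyloxymethyl) β-keto ester
Conditions: LDA (2.2 equiv), THF, −78 to −30 °C; BnOCH2Cl (1.1 equiv), −78 °C; AcOH quench
Reagents that add atoms: benzyl chloromethyl ether ClCOCc1ccccc1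
Why: Dianion alkylation of a β-keto ester (Weiler type); the dianion reacts only at its γ-carbon C10 because C6 carries the stabilized, less reactive enolate.

Step 7
Reactants: 7 C10-(benzyloxymethyl) β-keto ester
Product: 8 C10-allyl-C10-(benzyloxymethyl) β-keto ester
Conditions: LDA (2.2 equiv), THF/DMPU, −78 to −30 °C; allyl bromide, −78 to −20 °C; AcOH quench
Reagents that add atoms: allyl bromide C=CCBr
Why: Second γ-alkylation of the dianion; allyl bromide should approach C10 on the convex β face anti to C11 of ring C, so the benzyloxymethyl carbon (C20) ends α and the C10 quaternary center has the target configuration.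

Step 8
Reactants: 8 C10-allyl-C10-(benzyloxymethyl) β-keto ester
Product: 9 β-hydroxy ester (C5 carbinol)
Conditions: NaBH4, MeOH, −20 °C
Reagents that add atoms: none
Why: Borohydride reduction of the ketone of the β-keto ester with the ester untouched; the carbinol configuration is irrelevant because it is eliminated.

Step 9
Reactants: 9 β-hydroxy ester
Product: 10 C5 mesylate
Conditions: MsCl, Et3N, CH2Cl2, 0 °C
Reagents that add atoms: methanesulfonyl chloride CS(=O)(=O)Cl
Why: Sulfonylation of the secondary alcohol through sulfene prepares the elimination.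

Step 10
Reactants: 10 C5 mesylate
Product: 11 C5=C6 enoate
Conditions: DBU, toluene, 60 °C
Reagents that add atoms: none
Why: E1cB elimination through the C6 ester enolate should give the conjugated enoate whatever the mesylate configuration.

Step 11
Reactants: 11 C5=C6 enoate
Product: 12 C20 primary alcohol
Conditions: BCl3·SMe2, CH2Cl2, 0 °C; water work-up
Reagents that add atoms: none
Why: Lewis acid debenzylation (chloride attack on the boron-coordinated benzyl ether) frees the neopentyl alcohol without touching the alkenes, the vinyl bromide or the silyl ether.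

Step 12
Reactants: 12 C20 primary alcohol
Product: 13 C20 propionate
Conditions: (EtCO)2O, Et3N, DMAP (cat.), CH2Cl2, rt
Reagents that add atoms: propionic anhydride CCC(=O)OC(=O)CC
Why: DMAP-catalyzed acylation tethers the C19–C4–C18 unit to C20.

Step 13
Reactants: 13 C20 propionate
Product: 14 δ-lactone cis-fused to ring B (H5 β, 6β-ester)
Conditions: KHMDS (1.1 equiv), THF, −78 to −20 °C; AcOH quench
Reagents that add atoms: none
Why: Intramolecular Michael addition (6-exo-trig) of the propionate enolate carbon C4 to C5 forms the C4–C5 bond and the lactone; the short tether from the α-C20 forces C4 onto the α face of C5 (H5 β), and protonation of the C6 ester enolate should give the more stable 6β-ester trans to C4.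

Step 14
Reactants: 14 δ-lactone
Product: 15 C4-(1-hydroxyethyl) lactone
Conditions: LDA (1.2 equiv), THF, −78 °C; CH3CHO, −78 °C; AcOH quench
Reagents that add atoms: acetaldehyde CC=O
Why: Aldol addition of the lactone enolate (more acidic and less hindered than C6-H); acetaldehyde should attack C4 on the convex face anti to ring B, placing the new two-carbon group cis to the C10 allyl group and the methyl group on the ring B side.

Step 15
Reactants: 15 C4-(1-hydroxyethyl) lactone
Product: 16 C4-vinyl lactone
Conditions: Burgess reagent (MeO2CN−SO2N+Et3), toluene, 70 °C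
Reagents that add atoms: none
Why: Burgess syn-elimination; only the methyl group offers β-hydrogens, so the vinyl group is the only possible alkene.

Step 16
Reactants: 16 C4-vinyl lactone
Product: 17 tetracyclic Δ2-ene lactone (rings A, B, C and lactone)
Conditions: second-generation Grubbs catalyst (5 mol %), CH2Cl2, 40 °C
Reagents that add atoms: none
Why: Ring-closing metathesis of the cis-1,3-disposed C4 vinyl and C10 allyl groups closes ring A with the C2=C3 alkene; the 2-bromoalkene is inert to the catalyst.

Step 17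
Reactants: 17 tetracyclic Δ2-ene lactone
Product: 18 2β,3β-diol
Conditions: OsO4 (2 mol %), NMO (1.3 equiv), acetone/H2O, 0 °C to rt
Reagents that add atoms: osmium tetroxide O=[Os](=O)(=O)=O; N-methylmorpholine N-oxide C[N+]1([O-])CCOCC1; water O
Why: Upjohn dihydroxylation; OsO4 should attack C2=C3 from the exo β face opposite the lactone bridge, setting both carbinol centers, while the electron-poor vinyl bromide reacts far more slowly.

Step 18
Reactants: 18 2β,3β-diol
Product: 19 2β,3β-acetonide
Conditions: Me2C(OMe)2, PPTS (cat.), CH2Cl2, rt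
Reagents that add atoms: 2,2-dimethoxypropane COC(C)(C)OC
Why: Acetonide formation on the cis-diol protects it from the thiocarbonylation in step 20.

Step 19
Reactants: 19 2β,3β-acetonide
Product: 20 C13 alcohol with a C8 propargyl group
Conditions: TBAF·3H2O (6 equiv), DMF, 60 °C
Reagents that add atoms: none
Why: Fluoride cleaves the silyl ether and in the same pot effects E2 dehydrobromination of the 2-bromoalkene to the terminal alkyne (wet TBAF method), unveiling both partners of the key step.

Step 20
Reactants: 20 C13 alcohol with a C8 propargyl group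
Product: 21 C13 O-(imidazol-1-ylthiocarbonyl) derivative
Conditions: 1,1'-thiocarbonyldiimidazole, DMAP (cat.), 1,2-dichloroethane, 60 °C
Reagents that add atoms: 1,1'-thiocarbonyldiimidazole S=C(n1ccnc1)n1ccnc1
Why: Thiocarbonylation of the secondary alcohol gives the Barton–McCombie radical precursor.

Step 21
Reactants: 21 C13 O-(imidazol-1-ylthiocarbonyl) derivative
Product: 22 2,3-O-isopropylidene methyl ester of the target (ring D closed)
Conditions: Bu3SnH (1.5 equiv) and AIBN (0.2 equiv) added over 6 h by syringe pump, toluene (0.005 M), 110 °C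
Reagents that add atoms: none
Why: The tributyltin radical adds to the thiocarbonyl sulfur and β-scission releases the secondary C13 radical, which adds 5-exo-dig to C16 of the axial C8 propargyl group; the C17 σ-vinyl radical then takes hydrogen from Bu3SnH to give the exocyclic methylene and carry the chain. The closest known reaction type is the Barton–McCombie-initiated cyclization of a hex-5-ynyl radical, here the chain C13–C14–C8–C15–C16≡C17. Ring D (C8, C14, C13, C16, C15) closes in the 5-exo-dig mode and turns ring C into the bicyclo[3.2.1]octane. The only new stereocenter, C13, is fixed by the bridge, because the two-atom C15–C16 bridge can span C8 and C13 only on the β face set by the C8 quaternary center, so the configuration of the lost carbinol does not matter. The step needs cyclization to outrun hydrogen transfer to C13 and exo to beat endo attack; slow addition of Bu3SnH, the fully substituted C8 and the unhindered terminal alkyne should secure both, and the substrate has no other radical acceptor, halide or free hydroxyl. Two carbons that polar chemistry cannot join, a carbinol carbon and an unactivated alkyne carbon, are thus united while the temporary C13 oxygen is removed tracelessly.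

Step 22
Reactants: 22 2,3-O-isopropylidene methyl ester of the target
Product: 23 2,3-O-isopropylidene C7 carboxylic acid
Conditions: NaSEt (5 equiv), DMF, 90 °C; then 1 M HCl to pH 3
Reagents that add atoms: none
Why: SN2 demethylation by thiolate at the ester methyl carbon avoids hydroxide attack at the hindered C7 carbonyl and should leave lactone, acetonide and alkene intact, while the basic medium keeps C6 in the stable β configuration.

Step 23
Reactants: 23 2,3-O-isopropylidene C7 carboxylic acid
Product: 24 CNP0332607.1 (target)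
Conditions: AcOH/H2O (4:1), 45 °C
Reagents that add atoms: none
Why: Mild acid hydrolysis of the acetonide; the δ-lactone and the exocyclic alkene should tolerate warm aqueous acetic acid.

**Compound list**
1 | (R)-2-(but-3-en-1-yl)oxirane [(R)-1,2-epoxy-5-hexene] | C=CCC[C@@H]1CO1 | starting material
2 | (R)-oct-7-en-1-yn-4-ol | C#CC[C@H](O)CCC=C | intermediate
3 | (R)-tert-butyl(oct-7-en-1-yn-4-yloxy)diphenylsilane | C#CC[C@H](O[Si](c1ccccc1)(c1ccccc1)C(C)(C)C)CCC=C | intermediate
4 | methyl (R)-5-[(tert-butyldiphenylsilyl)oxy]non-8-en-2-ynoate | COC(=O)C#CC[C@H](O[Si](c1ccccc1)(c1ccccc1)C(C)(C)C)CCC=C | intermediate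
5 | methyl 6-[(tert-butyldiphenylsilyl)oxy]-2-oxo-3,3a,4,5,6,7-hexahydro-2H-indene-1-carboxylate, 3a-H and 6-O cis (C5 ketone, C6=C8, C9-H β, C13-OSi β) | COC(=O)C1=C2C[C@H](O[Si](c3ccccc3)(c3ccccc3)C(C)(C)C)CC[C@H]2CC1=O | intermediate
6 | methyl 7a-(2-bromoprop-2-en-1-yl)-6-[(tert-butyldiphenylsilyl)oxy]-2-oxooctahydro-1H-indene-1-carboxylate, cis-fused, bromoallyl cis to 3a-H (C8 quaternary) | COC(=O)C1C(=O)C[C@@H]2CC[C@@H](O[Si](c3ccccc3)(c3ccccc3)C(C)(C)C)C[C@]12CC(Br)=C | intermediate
7 | 3-[(benzyloxy)methyl] derivative of 6 (C20 on C10) | COC(=O)C1C(=O)C(COCc3ccccc3)[C@@H]2CC[C@@H](O[Si](c3ccccc3)(c3ccccc3)C(C)(C)C)C[C@]12CC(Br)=C | intermediate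
8 | 3-allyl-3-[(benzyloxy)methyl] derivative of 6 (C10 quaternary: CH2OBn α, allyl β) | COC(=O)C1C(=O)[C@](CC=C)(COCc3ccccc3)[C@@H]2CC[C@@H](O[Si](c3ccccc3)(c3ccccc3)C(C)(C)C)C[C@]12CC(Br)=C | intermediate
9 | 2-hydroxy analogue of 8 (C5 carbinol, β-hydroxy ester) | COC(=O)C1C(O)[C@](CC=C)(COCc3ccccc3)[C@@H]2CC[C@@H](O[Si](c3ccccc3)(c3ccccc3)C(C)(C)C)C[C@]12CC(Br)=C | intermediate
10 | 2-(methanesulfonyloxy) analogue of 8 (C5 mesylate) | COC(=O)C1C(OS(C)(=O)=O)[C@](CC=C)(COCc3ccccc3)[C@@H]2CC[C@@H](O[Si](c3ccccc3)(c3ccccc3)C(C)(C)C)C[C@]12CC(Br)=C | intermediate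
11 | methyl 3-allyl-3-[(benzyloxy)methyl]-7a-(2-bromoallyl)-6-[(tert-butyldiphenylsilyl)oxy]-3a,4,5,6,7,7a-hexahydro-3H-indene-1-carboxylate (C5=C6 enoate) | COC(=O)C1=C[C@](CC=C)(COCc3ccccc3)[C@@H]2CC[C@@H](O[Si](c3ccccc3)(c3ccccc3)C(C)(C)C)C[C@]12CC(Br)=C | intermediate
12 | 3-(hydroxymethyl) analogue of 11 (C20-OH) | COC(=O)C1=C[C@](CC=C)(CO)[C@@H]2CC[C@@H](O[Si](c3ccccc3)(c3ccccc3)C(C)(C)C)C[C@]12CC(Br)=C | intermediate
13 | C20 propionate of 12 | COC(=O)C1=C[C@](CC=C)(COC(=O)CC)[C@@H]2CC[C@@H](O[Si](c3ccccc3)(c3ccccc3)C(C)(C)C)C[C@]12CC(Br)=C | intermediate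
14 | tricyclic δ-lactone (C19(=O)–O–C20 across C4–C5–C10, cis-fused to ring B; H5 β, 6β-CO2Me, C4 bearing H and methyl) | COC(=O)[C@H]1[C@@H]2C(C)C(=O)OC[C@]2(CC=C)[C@@H]3CC[C@@H](O[Si](c4ccccc4)(c4ccccc4)C(C)(C)C)C[C@]13CC(Br)=C | intermediate
15 | C4-(1-hydroxyethyl)-C4-methyl lactone (hydroxyethyl cis to the C10 allyl group) | COC(=O)[C@H]1[C@@H]2[C@@](C)(C(C)O)C(=O)OC[C@]2(CC=C)[C@@H]3CC[C@@H](O[Si](c4ccccc4)(c4ccccc4)C(C)(C)C)C[C@]13CC(Br)=C | intermediate
16 | C4-methyl-C4-vinyl lactone (vinyl cis to the C10 allyl group) | COC(=O)[C@H]1[C@@H]2[C@@](C)(C=C)C(=O)OC[C@]2(CC=C)[C@@H]3CC[C@@H](O[Si](c4ccccc4)(c4ccccc4)C(C)(C)C)C[C@]13CC(Br)=C | intermediate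
17 | tetracyclic Δ2-ene 19,20-lactone methyl ester with C8 2-bromoallyl and C13 β-silyloxy groups | COC(=O)[C@H]1[C@@H]2[C@@]4(C)C=CC[C@@]2(COC4=O)[C@@H]3CC[C@@H](O[Si](c5ccccc5)(c5ccccc5)C(C)(C)C)C[C@]13CC(Br)=C | intermediate
18 | 2β,3β-diol of 17 | COC(=O)[C@H]1[C@@H]2[C@@]4(C)[C@@H](O)[C@@H](O)C[C@@]2(COC4=O)[C@@H]3CC[C@@H](O[Si](c5ccccc5)(c5ccccc5)C(C)(C)C)C[C@]13CC(Br)=C | intermediate
19 | 2β,3β-O-isopropylidene derivative of 18 | COC(=O)[C@H]1[C@@H]2[C@@]4(C)[C@H]6OC(C)(C)O[C@H]6C[C@@]2(COC4=O)[C@@H]3CC[C@@H](O[Si](c5ccccc5)(c5ccccc5)C(C)(C)C)C[C@]13CC(Br)=C | intermediate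
20 | C13 β-alcohol with C8 prop-2-yn-1-yl group (acetonide, methyl ester) | COC(=O)[C@H]1[C@@H]2[C@@]4(C)[C@H]6OC(C)(C)O[C@H]6C[C@@]2(COC4=O)[C@@H]3CC[C@@H](O)C[C@]13CC#C | intermediate
21 | C13 O-(1H-imidazol-1-ylthiocarbonyl) derivative of 20 | COC(=O)[C@H]1[C@@H]2[C@@]4(C)[C@H]6OC(C)(C)O[C@H]6C[C@@]2(COC4=O)[C@@H]3CC[C@@H](OC(=S)n5ccnc5)C[C@]13CC#C | intermediate
22 | 2,3-O-isopropylidene methyl ester of the target (16-methylene, rings A–D and lactone complete) | COC(=O)[C@H]1[C@@H]2[C@@]4(C)[C@H]6OC(C)(C)O[C@H]6C[C@@]2(COC4=O)[C@@H]3CC[C@@H]5C[C@]13CC5=C | intermediate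
23 | 2,3-O-isopropylidene derivative of the target acid | OC(=O)[C@H]1[C@@H]2[C@@]4(C)[C@H]6OC(C)(C)O[C@H]6C[C@@]2(COC4=O)[C@@H]3CC[C@@H]5C[C@]13CC5=C | intermediate
24 | CNP0332607.1 (2β,3β-dihydroxy 19,20-lactone gibberellin 7-acid) | C=C1C[C@]23C[C@H]1CC[C@H]2[C@]12COC(=O)[C@](C)([C@@H](O)[C@@H](O)C1)[C@H]2[C@@H]3C(=O)O | target

**Totals and risks**
Total step count: 23. Longest linear sequence: 23 steps (from 1).

Step 4: the electron-poor 1,7-enynoate may cyclocarbonylate sluggishly, with alkyne oligomerization or poor control at C9 taking over. The fallback sets out from 3: a cobalt-catalyzed Pauson–Khand reaction of the terminal alkyne (Co2(CO)8 10 mol %, tetramethylthiourea, CO 1 atm, benzene, 70 °C) should give the ester-free bicyclic enone F1; α-iodination (I2, pyridine, CH2Cl2) gives the α-iodoenone F2; palladium-catalyzed methoxycarbonylation (Pd(OAc)2, PPh3, CO, MeOH, Et3N) comes back to the route at 5.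

Step 13: the ester enolate may fail to reach the reactive rotamer and be consumed by proton transfer or intermolecular Claisen condensation instead of closing the lactone. The fallback sets out from 13: LDA and Me3SiCl at −78 °C give the trimethylsilyl ketene acetal F3, which is closed by an intramolecular Mukaiyama–Michael reaction (TiCl4, CH2Cl2, −78 °C) and comes back to the route at 14.

Step 21: the C13 radical may be reduced by the stannane before the slow 5-exo-dig closure, or the alkyne may be hydrostannylated. The fallback sets out from 20: Appel iodination (I2, PPh3, imidazole, toluene) gives the C13 iodide F4; iodine atom-transfer cyclization without any hydride donor ((Bu3Sn)2 10 mol %, sunlamp, benzene, 80 °C) gives the exocyclic vinyl iodide F5; reductive deiodination (Bu3SnH, AIBN, benzene, 80 °C) comes back to the route at 22.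

Further compounds
F1 | step 4 | 6-[(tert-butyldiphenylsilyl)oxy]-3,3a,4,5,6,7-hexahydro-2H-inden-2-one (ester-free enone, 3a-H and 6-O cis) | O=C1C=C2C[C@H](O[Si](c3ccccc3)(c3ccccc3)C(C)(C)C)CC[C@H]2C1
F2 | step 4 | 1-iodo derivative of F1 (α-iodoenone) | O=C1C(I)=C2C[C@H](O[Si](c3ccccc3)(c3ccccc3)C(C)(C)C)CC[C@H]2C1
F3 | step 13 | trimethylsilyl ketene acetal of the propionate 13 | COC(=O)C1=C[C@](CC=C)(COC(O[Si](C)(C)C)=CC)[C@@H]2CC[C@@H](O[Si](c3ccccc3)(c3ccccc3)C(C)(C)C)C[C@]12CC(Br)=C
F4 | step 21 | C13 α-iodide from 20 (inverted at C13) | COC(=O)[C@H]1[C@@H]2[C@@]4(C)[C@H]6OC(C)(C)O[C@H]6C[C@@]2(COC4=O)[C@@H]3CC[C@H](I)C[C@]13CC#C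
F5 | step 21 | 17-iodo derivative of 22 (exocyclic vinyl iodide, E/Z mixture) | COC(=O)[C@H]1[C@@H]2[C@@]4(C)[C@H]6OC(C)(C)O[C@H]6C[C@@]2(COC4=O)[C@@H]3CC[C@@H]5C[C@]13CC5=CI
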